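## Structural features

The target is a (2S)-flavanone: a phloroglucinol-type ring A (free hydroxyls at C5 and C7) is fused through C4a–C8a to the dihydropyranone ring C (O1, C2, C3, C4=O), and ring B, a para-hydroxyphenyl group, sits on C2. Ring B carries at C3', ortho to its hydroxyl, an (E)-7-hydroxy-3,7-dimethyloct-2-enyl chain, that is a trisubstituted alkene two atoms from the arene and a tertiary alcohol at the chain end. C2 is the only stereocentre and has no stereogenic neighbour, so its configuration cannot be relayed from anything in the molecule and must come from a reagent or catalyst. C2 is also the fragile point: it is benzylic, bonded to O1 and β to the C4 carbonyl, so base opens ring C by retro-oxa-Michael reaction to the achiral chalcone and racemises the flavanone. Other sensitive sites are the ArCH2–CH=C unit next to a phenol (acid closes it to a chroman, DDQ dehydrogenates it), the tertiary alcohol (ionisation) and the very electron-rich ring A. The real difficulty is enantiocontrol at C2 without a directing group, followed by installing the C4 carbonyl and unmasking four hydroxyls without touching C2 or the alkene. The key step exploits the fact that, with the C4 oxygen set aside, ring C is a 2-arylchroman whose O1–C2 and C3–C4 bonds are exactly the two bonds that a ring A ortho-quinone methide (O1=C8a–C4a=C4H2) forms with the vinyl group (C2=C3) of a ring B styrene.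

## Logic of the disconnections

22 to 21: the O–CH2 bonds of two acetals, one aryl ester C–O bond and one O–Si bond are cut. All four groups fall to one acidic methanolysis, so no base ever meets the flavanone. The forward step must be acidic enough for the C7 acetal yet spare the alkene and the tertiary alcohol.

21 to 20 to 19: the C4 oxygen is removed (C=O, then CH–OH, then CH2). Without the carbonyl, ring C is a plain chroman that can be cut by a cycloaddition, and the base-lability of C2 does not exist until the last two steps. The forward oxidation must pick C4–H over C2–H and over the side-chain ArCH2. Three oxygen donors on ring A favour C4, and an electron-poor acyloxy group on ring B disfavours the other two sites.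

19 to 17 (through 18): the ring B oxygen substituent is exchanged, acyl–O for silyl–O. The cycloaddition wants an electron-rich styrene, while the oxidation wants an electron-poor ring B. An aryl ester would also be cleaved by the ylide used to make the vinyl group, so the ester cannot be carried from the start. A one-flask exchange after the cycloaddition reconciles these demands. Fluoride must distinguish the aryl silyl ether from the hindered tertiary alkyl silyl ether.

17 to 15 and 12 (through 16): O1–C2 and C3–C4 are cut. This splits the molecule into two aromatic halves of similar size, each reachable in a few steps, and creates ring C and the only stereocentre in one event. The forward step must control the face of an unfunctionalised styrene by the catalyst alone. It must also keep the quinone methide from reacting with the side-chain alkene or with ring A of another molecule.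

12 to 11 (from 10) and 7: the aryl–CH2 bond at C3' is cut. An aryl-metal and a primary allylic bromide join here with the (E)-alkene taken unchanged from the terpene. This replaces an unreliable phenoxide C-alkylation by a halogen-directed coupling. It demands attack at the primary allylic carbon and tolerance of the vinyl group by the aryl-metal.

10 to 9 to 8: the vinyl C=C (olefination of an aldehyde) and the aryl O–Si bond are cut, leading to a commercial bromophenol aldehyde in which the bromine already marks C3'.

7 to 5 to 4 to 3 to 1: the C–Br bond, the ester C–O bond, the O–Si bond and the C7–O bond are cut in turn. The tertiary alcohol is protected before the allylic bromide is made, so a hydroxy-bromide that could cyclise is never formed. The hydration must select the remote alkene of 1 over the one next to the ester.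

15 to 14 to 13: the benzylic C–H (reduction of the aldehyde) and two acetal O–CH2 bonds are cut. The symmetry of 13 means only one bis-ether with a free chelated hydroxyl is possible. The reduction must stop at the alcohol, and 15 must be used fresh.

## Other disconnections considered

Alternative 1: The cut is C4a–C5, with ring A traced back to a 3-oxobutanoate chain on C8a of a preformed (2S)-2-aryl-2,3-dihydropyran-4-one A2. In the forward key step the dienolate of A2 attacks its own ester carbonyl (Claisen condensation) and the new ring enolises to the 5,7-dihydroxyflavanone A1.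
- In its favour: it mirrors the polyketide origin of ring A, delivers both ring A phenols free, and has the C4 carbonyl in place from the start, so no benzylic oxidation is needed; on this last point it is better than the chosen plan.
- Also in its favour: the stereocentre of A2 could be set by a catalytic asymmetric hetero-Diels–Alder reaction of an aldehyde, a reaction type with firm precedent, which again is better than the unproven enantiocontrol of the chosen plan.
- Against it: A2 is a polycarbonyl compound with several acidic sites. The strong base needed for the condensation can also expel O1 from the C3 enolate and erase C2, and the β-keto ester is deprotonated first, which lowers the electrophilicity of the ester.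
- Against it: attaching the keto ester chain to a sensitive vinylogous ester costs several steps.
- Comparison: structurally the chosen plan joins two stable arenes, while this one cyclises a labile open chain. Mechanistically it is an anionic condensation in the medium most dangerous to C2, against an acid-catalysed cycloaddition at low temperature. Step economy is about equal.

Alternative 2: The cut is the acyl–aryl bond C4–C4a. In the forward key step the carboxyl group of the (3S)-3-aryl-3-(3,5-diallyloxyphenoxy)propanoic acid A4 is activated and acylates the ether ring intramolecularly (Friedel–Crafts) to give the flavanone tris(allyl) ether A3.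
- In its favour: the nucleophilic ring is symmetric, so only one regioisomer can form, and the carbonyl is built directly.
- Also in its favour: the stereocentre of A4 can be set beforehand by established chemistry (asymmetric reduction, then etherification with inversion), and the allyl ethers leave under neutral zerovalent palladium conditions. On stereocontrol precedent and on the mildness of the last step this alternative is the equal or the better of the chosen plan.
- Against it: the C3–O bond of A4 is a benzylic aryl ether para to an alkoxy group and β to an activated acyl group. Under acylating acid it can ionise (racemisation) or lose the phenoxide to give a cinnamoyl derivative, and the alkene and allyl ethers are exposed to the same acid.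
- Against it: the etherification that makes A4 is itself prone to an ionising pathway at so electron-rich a benzylic carbon.
- Comparison: both plans close ring C. The chosen plan makes C2 and the ring together, while this one must carry a labile stereocentre through cationic conditions. The step count is similar or slightly higher.

Alternative 3: The cuts are C1'–C2' and C5'–C6' of ring B. In the forward key step 2-ethynylchromone A6 and the 2-silyloxy-3-alkyl-1,3-diene A7 undergo a (4+2) cycloaddition, and dehydrogenation with DDQ gives the protected flavone A5.
- In its favour: the position of the side chain on ring B is fixed by the diene, so no aryl-metal allylation is needed, the plan is convergent, and no self-condensing quinone methide is involved; on these points it is better than the chosen plan.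
- Against it: A5 is a flavone with sp2 C2, so the stereocentre is not addressed at all. A later enantioselective conjugate reduction of C2=C3 in the presence of the side-chain alkene and then a flavanone-safe deprotection would be needed.
- Against it: A7 is a skipped triene enol ether that is laborious to make and easily isomerised, and DDQ aromatisation next to a doubly allylic methylene is delicate.
- Comparison: on enantiocontrol the two plans are equal, since both rely on a catalyst without help from the substrate, but here it comes in an extra step. Mechanistically this alternative is a normal-demand carbocyclic cycloaddition, the chosen plan an inverse-demand heterocycloaddition. It is longer overall.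

Key step: step 10

Assumption: the sense of induction of the phosphoric acid in step 10 cannot be predicted with confidence; the enantiomer of the acid that furnishes the (2S)-flavan is the one used.

## Steps

Step 1
Reactants: 1 geranyl acetate
Product: 3 (2E)-7-hydroxy-3,7-dimethyloct-2-en-1-yl acetate, via organomercury adduct 2 (not isolated)
Conditions: Hg(OAc)2, THF/H2O (1:1), rt; then NaBH4, aq. NaOH, 0 °C, short contact
Reagents that add atoms: water, O
Why: Oxymercuration–demercuration (Markovnikov hydration); the remote trisubstituted alkene reacts first because the 2,3-alkene is inductively deactivated by the allylic acetate, water adds at the tertiary carbon, and the mercury-bearing carbon becomes CH2, so no stereocentre remains.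

Step 2
Reactants: 3 (2E)-7-hydroxy-3,7-dimethyloct-2-en-1-yl acetate
Product: 4 (2E)-3,7-dimethyl-7-(triethylsilyloxy)oct-2-en-1-yl acetate
Conditions: TESOTf, 2,6-lutidine, CH2Cl2, −78 → 0 °C
Reagents that add atoms: triethylsilyl triflate, CC[Si](CC)(CC)OS(=O)(=O)C(F)(F)F
Why: Silylation of a tertiary alcohol with a silyl triflate and a hindered base; the ester and the alkene are inert, and protecting now means the later allylic bromide never coexists with a free hydroxyl that could cyclise onto it.

Step 3
Reactants: 4 (2E)-3,7-dimethyl-7-(triethylsilyloxy)oct-2-en-1-yl acetate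
Product: 5 (2E)-3,7-dimethyl-7-(triethylsilyloxy)oct-2-en-1-ol
Conditions: K2CO3 (cat.), MeOH, 0 °C → rt
Reagents that add atoms: none
Why: Base-catalysed transesterification (methanolysis) of a primary acetate; the hindered tertiary triethylsilyl ether is stable to carbonate in methanol and the alkene geometry is untouched.

Step 4
Reactants: 5 (2E)-3,7-dimethyl-7-(triethylsilyloxy)oct-2-en-1-ol
Product: 7 (2E)-1-bromo-3,7-dimethyl-7-(triethylsilyloxy)oct-2-ene, via allylic mesylate 6 (not isolated)
Conditions: MsCl, Et3N, THF, −40 °C; then LiBr, THF, 0 °C
Reagents that add atoms: lithium bromide, [Li+].[Br-]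
Why: Sulfonylation followed by SN2 displacement with bromide, the standard neutral route to geranyl-type bromides; displacement at the primary carbon gives no allylic transposition and keeps the (E)-alkene, and 7 is used crude.

Step 5
Reactants: 8 3-bromo-4-hydroxybenzaldehyde
Product: 9 3-bromo-4-(triisopropylsilyloxy)benzaldehyde
Conditions: TIPSCl, imidazole, DMF, rt
Reagents that add atoms: chlorotriisopropylsilane, CC(C)[Si](Cl)(C(C)C)C(C)C
Why: Silylation of a phenol; the bulky triisopropylsilyl ether tolerates the ylide and the Grignard reagent of the next steps (no silyl shift to the ortho carbanion) and leaves the ring B oxygen a π-donor for the cycloaddition.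

Step 6
Reactants: 9 3-bromo-4-(triisopropylsilyloxy)benzaldehyde
Product: 10 (2-bromo-4-ethenylphenoxy)triisopropylsilane
Conditions: Ph3PCH3Br, NaHMDS, THF, 0 °C → rt
Reagents that add atoms: methyltriphenylphosphonium bromide, C[P+](c1ccccc1)(c1ccccc1)c1ccccc1.[Br-]
Why: Wittig methylenation of an aryl aldehyde; the ylide is formed completely before the aldehyde is added so that no free base attacks the aryl silyl ether, and the aryl bromide is inert.

Step 7
Reactants: 10 (2-bromo-4-ethenylphenoxy)triisopropylsilane; 7 (2E)-1-bromo-3,7-dimethyl-7-(triethylsilyloxy)oct-2-ene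
Product: 12 4-ethenyl-2-[(2E)-3,7-dimethyl-7-(triethylsilyloxy)oct-2-en-1-yl]-1-(triisopropylsilyloxy)benzene, via arylmagnesium bromide 11 (not isolated)
Conditions: Mg, LiCl, THF, 25 °C; then CuI (10 mol%), 7, −30 → 0 °C
Reagents that add atoms: none
Why: Magnesium insertion gives a vinyl-tolerant aryl Grignard reagent, and coupling with the allylic bromide under monovalent copper catalysis occurs at the primary carbon (SN2), since SN2′ attack would have to build a quaternary carbon; the (E)-alkene is not involved and is retained.

Step 8
Reactants: 13 2,4,6-trihydroxybenzaldehyde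
Product: 14 2-hydroxy-4,6-bis(methoxymethoxy)benzaldehyde
Conditions: MOMCl (2.1 equiv), iPr2NEt, CH2Cl2, 0 °C
Reagents that add atoms: chloromethyl methyl ether, COCCl
Why: O-alkylation of phenols with an amine base; the para hydroxyl and one ortho hydroxyl react, while the remaining ortho hydroxyl is held in a hydrogen bond to the aldehyde and resists alkylation, and the symmetry of 13 means only one bis-ether of this type can form.

Step 9
Reactants: 14 2-hydroxy-4,6-bis(methoxymethoxy)benzaldehyde
Product: 15 2-(hydroxymethyl)-3,5-bis(methoxymethoxy)phenol
Conditions: NaBH4, THF/MeOH, −10 °C; pH 7 buffer work-up; used at once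
Reagents that add atoms: none
Why: Borohydride reduction of an aryl aldehyde; low temperature, short time and a neutral quench stop at the salicyl alcohol, which is not stored because it ionises easily.

Step 10
Reactants: 15 2-(hydroxymethyl)-3,5-bis(methoxymethoxy)phenol; 12 4-ethenyl-2-[(2E)-3,7-dimethyl-7-(triethylsilyloxy)oct-2-en-1-yl]-1-(triisopropylsilyloxy)benzene
Product: 17 (2S)-5,7-bis(methoxymethoxy)-2-{3-[(2E)-3,7-dimethyl-7-(triethylsilyloxy)oct-2-en-1-yl]-4-(triisopropylsilyloxy)phenyl}chromane, via ortho-quinone methide 16 (not isolated)
Conditions: TRIP [3,3'-bis(2,4,6-triisopropylphenyl)-1,1'-binaphthyl-2,2'-diyl hydrogen phosphate] (10 mol%, one enantiomer, chosen for the (2S) product), 5 Å MS, toluene, −20 °C; 15 added over 8 h to 12 (1.5 equiv)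
Reagents that add atoms: none
Why: Proposed new method: the phosphoric acid protonates the benzylic hydroxyl of 15 and water leaves to give ortho-quinone methide 16, which stays hydrogen-bonded through its carbonyl oxygen (the future O1) to the chiral phosphate; the terminal vinyl carbon of 12 attacks the exocyclic methylene (future C4), and the positive charge building up at the benzylic carbon (future C2), stabilised by the para silyloxy group, is captured by O1 in the same event, an asynchronous inverse-demand hetero-Diels–Alder reaction. The closest known reaction types are the chiral phosphoric acid-catalysed (4+2) cycloadditions of quinone methides made in situ with ortho-hydroxystyrenes and the racemic thermal additions of ortho-quinone methides to electron-rich styrenes. Ring C closes by intermolecular (4+2) cycloaddition forming C3–C4 and O1–C2; in the stepwise limit the second bond is the collapse of the phenolic oxygen onto the benzylic cation to a six-membered ring. C2, the only new stereocentre, is set by the chiral phosphate, which is bound at O1 directly beside the forming O1–C2 bond and whose 2,4,6-triisopropylphenyl walls are expected to admit the styrene aryl group on one face only. Regiochemistry (aryl at C2) follows from polarity. Chemoselectivity for the vinyl group over the side-chain alkene and over Friedel–Crafts attack by ring A is secured by the para oxygen donor on the styrene, by the slow addition of 15 and by the excess of 12, and the symmetric ring A can give only one quinone methide. The silyl ethers, the acetals and the trisubstituted alkene are inert to this weak acid at −20 °C.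

Step 11
Reactants: 17 (2S)-5,7-bis(methoxymethoxy)-2-{3-[(2E)-3,7-dimethyl-7-(triethylsilyloxy)oct-2-en-1-yl]-4-(triisopropylsilyloxy)phenyl}chromane
Product: 19 4-[(2S)-5,7-bis(methoxymethoxy)chroman-2-yl]-2-[(2E)-3,7-dimethyl-7-(triethylsilyloxy)oct-2-en-1-yl]phenyl acetate, via free phenol 18 (not isolated)
Conditions: TBAF (1.1 equiv), THF, 0 °C; then Ac2O, Et3N, DMAP (cat.), 0 °C → rt
Reagents that add atoms: acetic anhydride, CC(=O)OC(C)=O
Why: Fluoride cleaves the aryl Si–O bond (phenoxide leaving group) far faster than the hindered tertiary alkyl Si–O bond, and the phenoxide is acetylated in the same flask; the acetate makes ring B electron-poor for the oxidation, and at this stage there is no carbonyl, so the brief basic conditions cannot affect C2.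

Step 12
Reactants: 19 4-[(2S)-5,7-bis(methoxymethoxy)chroman-2-yl]-2-[(2E)-3,7-dimethyl-7-(triethylsilyloxy)oct-2-en-1-yl]phenyl acetate
Product: 20 4-[(2S,4RS)-4-hydroxy-5,7-bis(methoxymethoxy)chroman-2-yl]-2-[(2E)-3,7-dimethyl-7-(triethylsilyloxy)oct-2-en-1-yl]phenyl acetate
Conditions: DDQ (1.3 equiv), CH2Cl2/pH 7 phosphate buffer (10:1), 0 °C → rt
Reagents that add atoms: water, O
Why: Benzylic hydride abstraction by DDQ at C4, whose cation is stabilised by O1 and the C5 oxygen (ortho) and the C7 oxygen (para), then capture by water, a reaction type established for 5,7-dialkoxyflavans; C2–H and the side-chain ArCH2 are attached to the acetoxy-deactivated ring B and should be left alone. The C4 carbinol forms as a mixture of epimers, which does not matter because it is oxidised next; any ketone 21 already formed is carried along.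

Step 13
Reactants: 20 4-[(2S,4RS)-4-hydroxy-5,7-bis(methoxymethoxy)chroman-2-yl]-2-[(2E)-3,7-dimethyl-7-(triethylsilyloxy)oct-2-en-1-yl]phenyl acetate
Product: 21 4-[(2S)-5,7-bis(methoxymethoxy)-4-oxochroman-2-yl]-2-[(2E)-3,7-dimethyl-7-(triethylsilyloxy)oct-2-en-1-yl]phenyl acetate
Conditions: Dess–Martin periodinane, NaHCO3, CH2Cl2, 0 °C → rt
Reagents that add atoms: none
Why: Dess–Martin oxidation of a secondary benzylic alcohol under buffered, non-basic conditions; both C4 epimers converge on the ketone, and C2, now β to a carbonyl, is not exposed to base.

Step 14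
Reactants: 21 4-[(2S)-5,7-bis(methoxymethoxy)-4-oxochroman-2-yl]-2-[(2E)-3,7-dimethyl-7-(triethylsilyloxy)oct-2-en-1-yl]phenyl acetate
Product: 22 (2S)-5,7-dihydroxy-2-{4-hydroxy-3-[(2E)-7-hydroxy-3,7-dimethyloct-2-en-1-yl]phenyl}-2,3-dihydro-4H-chromen-4-one (CNP0161524.1)
Conditions: 3 M aq. HCl, MeOH/THF, 40 °C, monitored and stopped at full conversion
Reagents that add atoms: none
Why: Acid-catalysed acetal exchange removes both methoxymethyl groups, and acidic methanolysis removes the aryl acetate and the triethylsilyl ether in the same operation; acid is chosen over base because base would open ring C by retro-oxa-Michael reaction and racemise C2, whereas flavanones hold their configuration in methanolic acid.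

## Compound list

1 | geranyl acetate | CC(C)=CCC/C(C)=C/COC(C)=O | starting material
2 | (2E)-6-(acetoxymercurio)-7-hydroxy-3,7-dimethyloct-2-en-1-yl acetate (racemic) | CC(=O)OC/C=C(\C)CCC([Hg]OC(C)=O)C(C)(C)O | intermediate (not isolated)
3 | (2E)-7-hydroxy-3,7-dimethyloct-2-en-1-yl acetate | CC(=O)OC/C=C(\C)CCCC(C)(C)O | intermediate
4 | (2E)-3,7-dimethyl-7-(triethylsilyloxy)oct-2-en-1-yl acetate | CC(=O)OC/C=C(\C)CCCC(C)(C)O[Si](CC)(CC)CC | intermediate
5 | (2E)-3,7-dimethyl-7-(triethylsilyloxy)oct-2-en-1-ol | OC/C=C(\C)CCCC(C)(C)O[Si](CC)(CC)CC | intermediate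
6 | (2E)-3,7-dimethyl-7-(triethylsilyloxy)oct-2-en-1-yl methanesulfonate | CS(=O)(=O)OC/C=C(\C)CCCC(C)(C)O[Si](CC)(CC)CC | intermediate (not isolated)
7 | (2E)-1-bromo-3,7-dimethyl-7-(triethylsilyloxy)oct-2-ene | BrC/C=C(\C)CCCC(C)(C)O[Si](CC)(CC)CC | intermediate
8 | 3-bromo-4-hydroxybenzaldehyde | O=Cc1ccc(O)c(Br)c1 | starting material
9 | 3-bromo-4-(triisopropylsilyloxy)benzaldehyde | O=Cc1ccc(O[Si](C(C)C)(C(C)C)C(C)C)c(Br)c1 | intermediate
10 | (2-bromo-4-ethenylphenoxy)triisopropylsilane | C=Cc1ccc(O[Si](C(C)C)(C(C)C)C(C)C)c(Br)c1 | intermediate
11 | [5-ethenyl-2-(triisopropylsilyloxy)phenyl]magnesium bromide | C=Cc1ccc(O[Si](C(C)C)(C(C)C)C(C)C)c([Mg]Br)c1 | intermediate (not isolated)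
12 | 4-ethenyl-2-[(2E)-3,7-dimethyl-7-(triethylsilyloxy)oct-2-en-1-yl]-1-(triisopropylsilyloxy)benzene | C=Cc1ccc(O[Si](C(C)C)(C(C)C)C(C)C)c(C/C=C(\C)CCCC(C)(C)O[Si](CC)(CC)CC)c1 | intermediate
13 | 2,4,6-trihydroxybenzaldehyde | O=Cc1c(O)cc(O)cc1O | starting material
14 | 2-hydroxy-4,6-bis(methoxymethoxy)benzaldehyde | O=Cc1c(O)cc(OCOC)cc1OCOC | intermediate
15 | 2-(hydroxymethyl)-3,5-bis(methoxymethoxy)phenol | OCc1c(O)cc(OCOC)cc1OCOC | intermediate
16 | 3,5-bis(methoxymethoxy)-6-methylidenecyclohexa-2,4-dien-1-one | C=C1C(=O)C=C(OCOC)C=C1OCOC | intermediate (not isolated)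
17 | (2S)-5,7-bis(methoxymethoxy)-2-{3-[(2E)-3,7-dimethyl-7-(triethylsilyloxy)oct-2-en-1-yl]-4-(triisopropylsilyloxy)phenyl}chromane | C/C(=C\Cc1cc([C@@H]2CCc3c(OCOC)cc(OCOC)cc3O2)ccc1O[Si](C(C)C)(C(C)C)C(C)C)CCCC(C)(C)O[Si](CC)(CC)CC | intermediate
18 | 4-[(2S)-5,7-bis(methoxymethoxy)chroman-2-yl]-2-[(2E)-3,7-dimethyl-7-(triethylsilyloxy)oct-2-en-1-yl]phenol | C/C(=C\Cc1cc([C@@H]2CCc3c(OCOC)cc(OCOC)cc3O2)ccc1O)CCCC(C)(C)O[Si](CC)(CC)CC | intermediate (not isolated)
19 | 4-[(2S)-5,7-bis(methoxymethoxy)chroman-2-yl]-2-[(2E)-3,7-dimethyl-7-(triethylsilyloxy)oct-2-en-1-yl]phenyl acetate | C/C(=C\Cc1cc([C@@H]2CCc3c(OCOC)cc(OCOC)cc3O2)ccc1OC(C)=O)CCCC(C)(C)O[Si](CC)(CC)CC | intermediate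
20 | 4-[(2S,4RS)-4-hydroxy-5,7-bis(methoxymethoxy)chroman-2-yl]-2-[(2E)-3,7-dimethyl-7-(triethylsilyloxy)oct-2-en-1-yl]phenyl acetate (mixture of C4 epimers) | C/C(=C\Cc1cc([C@@H]2CC(O)c3c(OCOC)cc(OCOC)cc3O2)ccc1OC(C)=O)CCCC(C)(C)O[Si](CC)(CC)CC | intermediate
21 | 4-[(2S)-5,7-bis(methoxymethoxy)-4-oxochroman-2-yl]-2-[(2E)-3,7-dimethyl-7-(triethylsilyloxy)oct-2-en-1-yl]phenyl acetate | C/C(=C\Cc1cc([C@@H]2CC(=O)c3c(OCOC)cc(OCOC)cc3O2)ccc1OC(C)=O)CCCC(C)(C)O[Si](CC)(CC)CC | intermediate
22 | (2S)-5,7-dihydroxy-2-{4-hydroxy-3-[(2E)-7-hydroxy-3,7-dimethyloct-2-en-1-yl]phenyl}-2,3-dihydro-4H-chromen-4-one | C/C(=C\Cc1cc([C@@H]2CC(=O)c3c(O)cc(O)cc3O2)ccc1O)CCCC(C)(C)O | target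

## Step count and least certain steps

Total: 14 steps. Longest linear sequence: 10 steps (steps 1, 2, 3, 4, 7, 10, 11, 12, 13, 14).

Step 10 (key step, proposed new method). What may go wrong: poor facial selectivity, because nothing on the styrene binds the phosphate; Friedel–Crafts self-condensation of the electron-rich salicyl alcohol or alkylation of ring A of the product by further quinone methide; cationic oligomerisation of the styrene. Fallback with known chemistry: 15 and 12 are heated without chiral acid in toluene at 80 °C, the thermal generation of 16 and racemic cycloaddition being a known reaction type for electron-rich styrenes, to give the racemic flavan F1. The enantiomers are separated by preparative chromatography on a cellulose tris(3,5-dimethylphenylcarbamate) phase, the (2R)-flavan F2 is set aside, and the (2S)-enantiomer is 17, where the route is rejoined.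

Step 12. What may go wrong: loss of a proton from the C4 cation to give the flav-3-ene and further dehydrogenation to a flavylium ion, which destroys C2; over-oxidation; hydride abstraction at the side-chain ArCH2 if excess oxidant is present. Fallback: 19 is taken directly to 21 by single-electron benzylic oxidation with IBX (2-iodoxybenzoic acid) in DMSO/fluorobenzene at 70 °C. This proceeds through the arene radical cation of the most electron-rich ring (ring A) and gives the ketone without passing through the ionisable alcohol 20; no new compound is formed (F0), and the route is rejoined at 21.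

Step 14. What may go wrong: acid-induced addition of the liberated ring B phenol to the side-chain alkene (chroman formation), ionisation of the tertiary alcohol (elimination or methyl ether formation), or incomplete cleavage of the C7 acetal. Fallback: a staged deprotection from 21 without strong Brønsted acid. TMSOTf and 2,2'-bipyridyl in CH2Cl2 at 0 °C followed by water convert both aryl methoxymethyl ethers through silyl ethers into phenols, giving the 5,7-dihydroxyflavanone acetate F3. NH4OAc in aqueous MeOH at rt removes the aryl acetate to give the trihydroxyflavanone triethylsilyl ether F4. HF·pyridine in THF/pyridine at 0 °C removes the silyl group and gives 22.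

Step 9. What may go wrong: over-reduction, by loss of hydroxide from the phenoxide to a quinone methide and a second hydride addition, and acid-triggered self-condensation of the product during work-up. Fallback: 14 is silylated (TBSOTf, 2,6-lutidine, CH2Cl2) to 2-(tert-butyldimethylsilyloxy)-4,6-bis(methoxymethoxy)benzaldehyde F5. Reduction with NaBH4 gives [2-(tert-butyldimethylsilyloxy)-4,6-bis(methoxymethoxy)phenyl]methanol F6, in which no free phenoxide can expel the benzylic oxygen. TBAF in THF at 0 °C just before use returns 15.

Step 7. What may go wrong: SN2′ coupling to the branched isomer, erosion of the (E)-geometry, homocoupling of the allylic bromide, or sluggish magnesium insertion next to the bulky silyl ether. Fallback: 11 is quenched with 2-isopropoxy-4,4,5,5-tetramethyl-1,3,2-dioxaborolane to give the aryl pinacol boronate F7. This is joined to 7 by Suzuki–Miyaura coupling (Pd(PPh3)4, zerovalent palladium, K3PO4, THF/H2O, 50 °C), in which the aryl group is delivered to the less hindered terminus of the allyl-palladium intermediate, giving 12.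

Step 1. What may go wrong: partial saponification of the allylic acetate during the basic demercuration, mercury-induced cation–olefin cyclisation, and carry-over of mercury residues. Fallback: 1 is epoxidised at the remote alkene (mCPBA, NaHCO3, CH2Cl2, 0 °C) to the epoxy acetate F8. LiAlH4 in THF at 0 °C opens the epoxide at its secondary carbon and removes the acetate, giving (2E)-3,7-dimethyloct-2-ene-1,7-diol F9. TESOTf (2.2 equiv) and 2,6-lutidine give the bis(triethylsilyl) ether F10, and PPTS in MeOH at 0 °C cleaves only the primary allylic silyl ether, returning the route at 5.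

## Further compounds

F1 | step 10 | racemic 5,7-bis(methoxymethoxy)-2-{3-[(2E)-3,7-dimethyl-7-(triethylsilyloxy)oct-2-en-1-yl]-4-(triisopropylsilyloxy)phenyl}chromane | C/C(=C\Cc1cc(C2CCc3c(OCOC)cc(OCOC)cc3O2)ccc1O[Si](C(C)C)(C(C)C)C(C)C)CCCC(C)(C)O[Si](CC)(CC)CC
F2 | step 10 | (2R)-5,7-bis(methoxymethoxy)-2-{3-[(2E)-3,7-dimethyl-7-(triethylsilyloxy)oct-2-en-1-yl]-4-(triisopropylsilyloxy)phenyl}chromane | C/C(=C\Cc1cc([C@H]2CCc3c(OCOC)cc(OCOC)cc3O2)ccc1O[Si](C(C)C)(C(C)C)C(C)C)CCCC(C)(C)O[Si](CC)(CC)CC
F0 | step 12 | none | none
F3 | step 14 | 4-[(2S)-5,7-dihydroxy-4-oxochroman-2-yl]-2-[(2E)-3,7-dimethyl-7-(triethylsilyloxy)oct-2-en-1-yl]phenyl acetate | C/C(=C\Cc1cc([C@@H]2CC(=O)c3c(O)cc(O)cc3O2)ccc1OC(C)=O)CCCC(C)(C)O[Si](CC)(CC)CC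
F4 | step 14 | (2S)-5,7-dihydroxy-2-{4-hydroxy-3-[(2E)-3,7-dimethyl-7-(triethylsilyloxy)oct-2-en-1-yl]phenyl}chroman-4-one | C/C(=C\Cc1cc([C@@H]2CC(=O)c3c(O)cc(O)cc3O2)ccc1O)CCCC(C)(C)O[Si](CC)(CC)CC
F5 | step 9 | 2-(tert-butyldimethylsilyloxy)-4,6-bis(methoxymethoxy)benzaldehyde | COCOc1cc(OCOC)c(C=O)c(O[Si](C)(C)C(C)(C)C)c1
F6 | step 9 | [2-(tert-butyldimethylsilyloxy)-4,6-bis(methoxymethoxy)phenyl]methanol | COCOc1cc(OCOC)c(CO)c(O[Si](C)(C)C(C)(C)C)c1
F7 | step 7 | 2-[5-ethenyl-2-(triisopropylsilyloxy)phenyl]-4,4,5,5-tetramethyl-1,3,2-dioxaborolane | C=Cc1ccc(O[Si](C(C)C)(C(C)C)C(C)C)c(B2OC(C)(C)C(C)(C)O2)c1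
F8 | step 1 | (2E)-5-(3,3-dimethyloxiran-2-yl)-3-methylpent-2-en-1-yl acetate (racemic) | CC(=O)OC/C=C(\C)CCC1OC1(C)C
F9 | step 1 | (2E)-3,7-dimethyloct-2-ene-1,7-diol | OC/C=C(\C)CCCC(C)(C)O
F10 | step 1 | (2E)-3,7-dimethyl-1,7-bis(triethylsilyloxy)oct-2-ene | CC[Si](CC)(CC)OC/C=C(\C)CCCC(C)(C)O[Si](CC)(CC)CC
A1 | alternative 1 | (2S)-5,7-dihydroxy-2-{3-[(2E)-7-hydroxy-3,7-dimethyloct-2-en-1-yl]-4-(methoxymethoxy)phenyl}chroman-4-one | C/C(=C\Cc1cc([C@@H]2CC(=O)c3c(O)cc(O)cc3O2)ccc1OCOC)CCCC(C)(C)O
A2 | alternative 1 | methyl 4-[(2S)-2-{3-[(2E)-7-hydroxy-3,7-dimethyloct-2-en-1-yl]-4-(methoxymethoxy)phenyl}-4-oxo-3,4-dihydro-2H-pyran-6-yl]-3-oxobutanoate | COC(=O)CC(=O)CC1=CC(=O)C[C@@H](c2ccc(OCOC)c(C/C=C(\C)CCCC(C)(C)O)c2)O1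
A3 | alternative 2 | (2S)-5,7-bis(allyloxy)-2-{4-(allyloxy)-3-[(2E)-7-(tert-butyldimethylsilyloxy)-3,7-dimethyloct-2-en-1-yl]phenyl}chroman-4-one | C/C(=C\Cc1cc([C@@H]2CC(=O)c3c(OCC=C)cc(OCC=C)cc3O2)ccc1OCC=C)CCCC(C)(C)O[Si](C)(C)C(C)(C)C
A4 | alternative 2 | (3S)-3-{4-(allyloxy)-3-[(2E)-7-(tert-butyldimethylsilyloxy)-3,7-dimethyloct-2-en-1-yl]phenyl}-3-[3,5-bis(allyloxy)phenoxy]propanoic acid | OC(=O)C[C@H](Oc1cc(OCC=C)cc(OCC=C)c1)c1ccc(OCC=C)c(C/C=C(\C)CCCC(C)(C)O[Si](C)(C)C(C)(C)C)c1
A5 | alternative 3 | 2-{4-(tert-butyldimethylsilyloxy)-3-[(2E)-3,7-dimethyl-7-(triethylsilyloxy)oct-2-en-1-yl]phenyl}-5,7-bis(methoxymethoxy)-4H-chromen-4-one | C/C(=C\Cc1cc(-c2cc(=O)c3c(OCOC)cc(OCOC)cc3o2)ccc1O[Si](C)(C)C(C)(C)C)CCCC(C)(C)O[Si](CC)(CC)CC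
A6 | alternative 3 | 2-ethynyl-5,7-bis(methoxymethoxy)-4H-chromen-4-one | C#Cc1cc(=O)c2c(OCOC)cc(OCOC)cc2o1
A7 | alternative 3 | (5E)-2-(tert-butyldimethylsilyloxy)-6,10-dimethyl-3-methylidene-10-(triethylsilyloxy)undeca-1,5-diene | C=C(O[Si](C)(C)C(C)(C)C)C(=C)C/C=C(\C)CCCC(C)(C)O[Si](CC)(CC)CC
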